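The leftover I started from stood in the summer run at 4.00 h: 10.9% of target beside 57.8% of other capture product, a share of 15.9%, and I wanted to know what becomes of that share when one nucleophile is fed in instead of charged.

the same everywhere: substrate 0.10 M
- summer: first nucleophile 0.10 M; second nucleophile 0.10 M; capture agent 0.010 M; run made earlier
- midnight: first nucleophile 0.10 M; second nucleophile 0.067 M; capture agent 0.010 M; run made earlier
- spring: first nucleophile 0.10 M; second nucleophile 0.15 M; capture agent 0.010 M; run made earlier
- dawn: first nucleophile 0.050 M; second nucleophile 0.10 M; capture agent 0.010 M; run made earlier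
- eta: first nucleophile 0.100 M (in portions, 2, over 1.5 h); second nucleophile 0.100 M; capture agent 0.0100 M; first portion at the start, last at 1.5 h; time 4.0 h
- alpha: first nucleophile 0.100 M (fed, over 1.5 h); second nucleophile 0.100 M; capture agent 0.0100 M; all else is in the flask from the start; the feed brings no volume worth counting; time 4.0 h
- gamma: first nucleophile 0.100 M; second nucleophile 0.100 M (fed, over 1.5 h); capture agent 0.0100 M; all else is in the flask from the start; the feed brings no volume worth counting; time 4.0 h
- beta: first nucleophile 0.100 M; second nucleophile 0.100 M; capture agent 0.0100 M; everything together at the start; time 4.0 h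

| run | time / h | target / % | other capture product / % |
|---|---|---|---|
| summer | 0.333 | 4.9 | 13.2 |
| summer | 0.667 | 7.8 | 22.7 |
| summer | 1.00 | 10.4 | 31.1 |
| summer | 2.00 | 12.4 | 47.5 |
| summer | 4.00 | 10.9 | 57.8 |
| midnight | 0.200 | 4.1 | 7.7 |
| midnight | 0.333 | 6.1 | 9.4 |
| midnight | 0.667 | 11.4 | 19.1 |
| midnight | 1.33 | 17.6 | 32.3 |
| midnight | 2.50 | 21.1 | 42.8 |
| spring | 0.200 | 2.0 | 7.6 |
| spring | 0.333 | 5.0 | 14.9 |
| spring | 0.667 | 5.9 | 26.1 |
| spring | 1.33 | 8.0 | 42.3 |
| spring | 2.50 | 7.5 | 58.7 |
| dawn | 0.200 | 3.7 | 8.9 |
| dawn | 0.333 | 4.9 | 14.1 |
| dawn | 0.667 | 4.2 | 25.8 |
| dawn | 1.33 | 8.8 | 44.4 |
| dawn | 2.50 | 10.4 | 61.2 |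

(standard deviation of a reading: 1 percentage point)

- a reading or a percentage of target counts all its forms, free or not

1. which flask leads in share of target in target plus other capture product ("all alike" within 1.5 percentage points) (eta / alpha / gamma / beta / all alike)
2. share of target in target plus other capture product at the end, eta
3. share of target in target plus other capture product at the end, alpha
4. share of target in target plus other capture product at the end, gamma
5. share of target in target plus other capture product at the end, beta

At 0.667 h the two products together read 30.5% in summer, 30.5% in midnight, 32.0% in spring and 30.0% in dawn, although the nucleophile charges differ, so I took a slow opening of the substrate as the rate-limiting step, with the two nucleophiles competing for whatever it releases. The first readings of summer, midnight and spring average 2.68, the selectivity factor, meaning other capture product made per target at equal levels of the two nucleophiles; dawn gave 1.20 on its first reading and 3.07 on its third, which I read as scatter on either side. The split of fresh capture towards target is then the first nucleophile's level divided by that level plus the factor times the second nucleophile's level.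

I then ran the flasks slowly in my head. In the first instants of gamma the second nucleophile is only arriving, so the split leans to target, while alpha leans the other way. Midway through the feed, with 0.0500 M fed, gamma's split is 42.8%, more than the 27.2% of beta at its charges, and alpha's is 15.7%, less; eta, starting with 0.0500 M standing, I put beside alpha. Summer had 59.9% captured by 2.00 h, against 68.7% at the end. Summer's target read 12.4% at 2.00 h and 10.9% at 4.00 h, and its final share was 0.583 of its split, so, assuming the same fraction elsewhere, my own reckoning came to 24.9% for gamma, 9.18% for alpha and eta, and 15.9% for beta.

The forecast, a separate reckoning from mine with figures of its own, named gamma, with 14% for eta, 14% for alpha, 24% for gamma and 16% for beta, gamma's figure resting on “a big early target share”.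

The flask gave gamma in the lead, with 10.7% for eta, 9.69% for alpha, 31.9% for gamma and 14.8% for beta, and at 4.00 h gamma held 14.4% as crystals, counted within its 22.6% of target, more than the 2.12% of beta.

    first nucleophile + target → over-reaction product (k = 0.172 M⁻¹ min⁻¹)
    open intermediate + capture agent → trapped intermediate (k = 0.258 M⁻¹ min⁻¹)
    second nucleophile + open intermediate → other capture product (k = 919 M⁻¹ min⁻¹)
    crystals ⇌ target, rate k4*(cs4 - [target]) while solid is left; crystals form when [target] > cs4 (solubility = 8.20 mM, k = 2.82 min⁻¹)
    substrate → open intermediate (k = 0.0104 min⁻¹)
    open intermediate → solvolysis product (k = 1.61 min⁻¹)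
    first nucleophile + open intermediate → target (k = 427 M⁻¹ min⁻¹)

For a flask like alpha but charged with 0.040 M of second nucleophile, the factor 2.68 applied to the whole charges gives a split of 48.3%, and that flask ended with a share of 48.4%.

The data were generated by integration with constants of no real substance; the scatter is artificial.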